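**Retrosynthetic overview**
- The O3 ester bond is cut last, giving (3R)-β-cryptoxanthin and palmitoleic acid, so the (9Z)-alkene of the acyl chain never meets ruthenium.
- C7=C8 is cut by a Wittig disconnection into a ring A C10 phosphonium salt and the C30 aldehyde β-apo-8′-carotenal, which brings ring B and the whole polyene.
- The route rests on ring A: a cyclohexene whose only double bond, the fully substituted C5=C6, lies next to quaternary C1, while C3–C4–C5(CH3) is a methallyl carbinol unit. C5=C6 is therefore opened to an acyclic 1,7-diene with two 1,1-disubstituted alkenes, closed again by olefin metathesis.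
- In that diene, C3 is set (R) by reagent-controlled methallylboration of an aldehyde, and quaternary C1 by a Johnson–Claisen rearrangement of a mono-protected 2-isopropylidene-1,3-diol.
- Ring order: ring A is the only ring formed (step 7); ring B is bought intact.

Key step: step 7

Remark on the chemistry: the sense of induction in step 5 is assigned on the usual chair model for B-allyl- and B-methallyldiisopinocampheylboranes (reagent of the (−)-α-pinene series adds to the Re face of an α-unbranched aldehyde). The configuration of the carbinol would be checked by Mosher ester analysis; the antipodal reagent is equally available.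

**Step 1**
Reactants: 1 diethyl isopropylidenemalonate
Product: 2 2-(propan-2-ylidene)propane-1,3-diol
Conditions: i-Bu2AlH (4.5 equiv), CH2Cl2, −78 °C to 0 °C; aq. potassium sodium tartrate
Reagents that add atoms: none
Why: Ester reduction with the electrophilic hydride i-Bu2AlH should go by 1,2-addition at both carbonyls, the tetrasubstituted alkene being too hindered for conjugate reduction, to give the allylic diol.

**Step 2**
Reactants: 2 2-(propan-2-ylidene)propane-1,3-diol
Product: 3 2-{[(4-methoxybenzyl)oxy]methyl}-3-methylbut-2-en-1-ol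
Conditions: NaH (1.0 equiv), THF, 0 °C; 4-methoxybenzyl chloride (0.95 equiv), Bu4NI (cat.), THF/DMF, 0 °C to rt
Reagents that add atoms: 4-methoxybenzyl chloride, COc1ccc(CCl)cc1
Why: Williamson etherification of the mono-alkoxide of a symmetrical diol has no regiochemical issue, and limiting base and halide to one equivalent should favour the mono-ether, unreacted diol being recycled.

**Step 3**
Reactants: 3 2-{[(4-methoxybenzyl)oxy]methyl}-3-methylbut-2-en-1-ol
Product: 5 ethyl 4-{[(4-methoxybenzyl)oxy]methyl}-3,3-dimethylpent-4-enoate, via ketene acetal 4 (not isolated)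
Conditions: MeC(OEt)3 (6 equiv), EtCO2H (5 mol%), 140 °C, EtOH distilled off
Reagents that add atoms: triethyl orthoacetate, CC(OCC)(OCC)OCC
Why: Johnson–Claisen rearrangement: the [3,3] shift of ketene acetal 4 delivers the CH2CO2Et unit to the isopropylidene carbon, creating quaternary C1 and leaving the 1,1-disubstituted alkene at C6.

**Step 4**
Reactants: 5 ethyl 4-{[(4-methoxybenzyl)oxy]methyl}-3,3-dimethylpent-4-enoate
Product: 6 4-{[(4-methoxybenzyl)oxy]methyl}-3,3-dimethylpent-4-enal
Conditions: i-Bu2AlH (1.1 equiv), CH2Cl2, −78 °C; MeOH, aq. potassium sodium tartrate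
Reagents that add atoms: none
Why: Partial ester reduction should stop at the aldehyde because the tetrahedral aluminium hemiacetal is stable at −78 °C and collapses only on work-up.

**Step 5**
Reactants: 6 4-{[(4-methoxybenzyl)oxy]methyl}-3,3-dimethylpent-4-enal; 7 methallylmagnesium chloride
Product: 10 (4R)-7-{[(4-methoxybenzyl)oxy]methyl}-2,6,6-trimethylocta-1,7-dien-4-ol, via B-methallyldiisopinocampheylborane 8 (not isolated), via borinate ester 9 (not isolated)
Conditions: Ipc2BOMe of the (−)-α-pinene series (1.3 equiv), 7 (1.2 equiv), Et2O, 0 °C to rt, 1 h; 6, −78 °C, 3 h; then 3 M NaOH, 30% H2O2, rt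
Reagents that add atoms: none
Why: Brown asymmetric methallylboration: reagent 8 transfers its methallyl group through a closed chair transition state in which the isopinocampheyl groups of the (−)-α-pinene series expose the Re face of the achiral aldehyde, so the C3 carbinol should form as (R) under reagent control, and oxidative work-up cleaves borinate 9.

**Step 6**
Reactants: 10 (4R)-7-{[(4-methoxybenzyl)oxy]methyl}-2,6,6-trimethylocta-1,7-dien-4-ol
Product: 11 tert-butyl{[(4R)-7-{[(4-methoxybenzyl)oxy]methyl}-2,6,6-trimethylocta-1,7-dien-4-yl]oxy}dimethylsilane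
Conditions: t-BuMe2SiCl (1.5 equiv), imidazole (3 equiv), DMF, rt
Reagents that add atoms: tert-butyldimethylsilyl chloride, CC(C)(C)[Si](C)(C)Cl
Why: Standard silylation of a secondary alcohol; the ether keeps the carbinol from ruthenium-hydride redox isomerisation in step 7 and does not touch the stereocentre.

**Step 7**
Reactants: 11 tert-butyl{[(4R)-7-{[(4-methoxybenzyl)oxy]methyl}-2,6,6-trimethylocta-1,7-dien-4-yl]oxy}dimethylsilane
Product: 12 tert-butyl{[(1R)-4-{[(4-methoxybenzyl)oxy]methyl}-3,5,5-trimethylcyclohex-3-en-1-yl]oxy}dimethylsilane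
Conditions: RuCl2[1,3-bis(2-methylphenyl)imidazolidin-2-ylidene](=CH-C6H4-2-O-i-Pr) (2 × 5 mol%), 1,4-benzoquinone (10 mol%), toluene (0.01 M), 100 °C, argon sparge
Reagents that add atoms: none
Why: The 14-electron ruthenium carbene should first exchange with the less hindered methallyl alkene to give a disubstituted carbene at C5, which adds across the C6 methylene in an intramolecular [2+2] step; cycloreversion of the ruthenacyclobutane releases the C5=C6 alkene and [Ru]=CH2, and loss of ethylene makes the sequence irreversible. The closest known reaction type is ring-closing metathesis of two 1,1-disubstituted alkenes to tetrasubstituted cyclohexenes, for which the small N-(2-methylphenyl) carbene ligand is suited; the quaternary C1 next to C6 makes this a demanding member of that class. Ring A is closed as a six-membered ring by intramolecular metathesis between C5 and C6 of the 1,7-diene. No stereocentre is formed, and C3, two bonds from either alkene and masked as its silyl ether, is carried through unchanged. The step needs cyclisation to win over oligomerisation and over alkene migration: the gem-dimethyl group at C1 and the branched C3 fold the chain (Thorpe–Ingold effect), 1,1-disubstituted alkenes hardly cross-couple at 0.01 M, and 1,4-benzoquinone intercepts ruthenium hydrides.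

**Step 8**
Reactants: 12 tert-butyl{[(1R)-4-{[(4-methoxybenzyl)oxy]methyl}-3,5,5-trimethylcyclohex-3-en-1-yl]oxy}dimethylsilane
Product: 13 [(4R)-4-{[tert-butyl(dimethyl)silyl]oxy}-2,6,6-trimethylcyclohex-1-en-1-yl]methanol
Conditions: DDQ (1.2 equiv), CH2Cl2/pH 7 phosphate buffer (10:1), 0 °C
Reagents that add atoms: none
Why: Oxidative cleavage of the 4-methoxybenzyl ether by benzylic hydride abstraction and hydrolysis of the oxocarbenium ion should spare the silyl ether and the tetrasubstituted alkene, low temperature and a small excess limiting over-oxidation of the allylic alcohol.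

**Step 9**
Reactants: 13 [(4R)-4-{[tert-butyl(dimethyl)silyl]oxy}-2,6,6-trimethylcyclohex-1-en-1-yl]methanol
Product: 14 {[(4R)-4-hydroxy-2,6,6-trimethylcyclohex-1-en-1-yl]methyl}triphenylphosphonium bromide
Conditions: PPh3·HBr (1.3 equiv), MeOH, rt, 48 h, dark; recrystallisation (CH2Cl2/EtOAc)
Reagents that add atoms: triphenylphosphine hydrobromide, [Br-].c1ccc(cc1)[PH+](c1ccccc1)c1ccccc1
Why: Acid-promoted ionisation of the allylic alcohol and capture of the allyl cation by PPh3 at primary C7 should give the salt, while the same methanolic HBr cleaves the silyl ether by methanolysis; the non-allylic C3 hydroxyl does not ionise, and crystallisation of the salt offers an upgrade of enantiomeric purity.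

**Step 10**
Reactants: 14 {[(4R)-4-hydroxy-2,6,6-trimethylcyclohex-1-en-1-yl]methyl}triphenylphosphonium bromide; 15 β-apo-8′-carotenal
Product: 17 (3R)-β-cryptoxanthin [(3R)-β,β-caroten-3-ol], via phosphorus ylide 16 (not isolated)
Conditions: 14 (1.3 equiv), NaOMe (1.3 equiv), CH2Cl2/MeOH, 0 °C to rt, dark, argon; then heptane, reflux (Z to E equilibration); crystallisation from CH2Cl2/MeOH
Reagents that add atoms: none
Why: Wittig olefination of the semi-stabilised allylic ylide 16 with the C30 enal forms C7=C8; the (7Z) isomer is disfavoured by the ring methyl groups, residual Z isomers should equilibrate thermally to the all-E polyene, and the free C3 hydroxyl is tolerated.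

**Step 11**
Reactants: 17 (3R)-β-cryptoxanthin; 18 palmitoleic acid [(9Z)-hexadec-9-enoic acid]
Product: 19 (3R)-β,β-caroten-3-yl (9Z)-hexadec-9-enoate (CNP0382087.1)
Conditions: 18 (1.5 equiv), DCC (1.5 equiv), DMAP (0.2 equiv), CH2Cl2, 0 °C to rt, dark, argon
Reagents that add atoms: none
Why: Steglich esterification acylates the secondary C3 hydroxyl at oxygen, so the C3 configuration is retained, and the neutral conditions should leave the polyene and the (9Z)-alkene of the acyl chain unchanged.

**Compound list**
1 | diethyl isopropylidenemalonate | CCOC(=O)C(=C(C)C)C(=O)OCC | starting material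
2 | 2-(propan-2-ylidene)propane-1,3-diol | OCC(CO)=C(C)C | intermediate
3 | 2-{[(4-methoxybenzyl)oxy]methyl}-3-methylbut-2-en-1-ol | OCC(COCc1ccc(OC)cc1)=C(C)C | intermediate
4 | mixed ketene acetal (1-ethoxyvinyl ether of 3), formed in the flask | C=C(OCC)OCC(COCc1ccc(OC)cc1)=C(C)C | intermediate
5 | ethyl 4-{[(4-methoxybenzyl)oxy]methyl}-3,3-dimethylpent-4-enoate | CCOC(=O)CC(C)(C)C(=C)COCc1ccc(OC)cc1 | intermediate
6 | 4-{[(4-methoxybenzyl)oxy]methyl}-3,3-dimethylpent-4-enal | O=CCC(C)(C)C(=C)COCc1ccc(OC)cc1 | intermediate
7 | methallylmagnesium chloride (commercial THF solution, otherwise from methallyl chloride and Mg) | C=C(C)C[Mg]Cl | starting material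
8 | B-methallyldiisopinocampheylborane of the (−)-α-pinene series, formed in the flask | C=C(C)CB([C@H]1C[C@H]2C[C@@H]([C@@H]1C)C2(C)C)[C@H]1C[C@H]2C[C@@H]([C@@H]1C)C2(C)C | intermediate
9 | diisopinocampheylborinate ester of 10, formed in the flask | C=C(C)C[C@@H](OB([C@H]1C[C@H]2C[C@@H]([C@@H]1C)C2(C)C)[C@H]1C[C@H]2C[C@@H]([C@@H]1C)C2(C)C)CC(C)(C)C(=C)COCc1ccc(OC)cc1 | intermediate
10 | (4R)-7-{[(4-methoxybenzyl)oxy]methyl}-2,6,6-trimethylocta-1,7-dien-4-ol | C=C(C)C[C@@H](O)CC(C)(C)C(=C)COCc1ccc(OC)cc1 | intermediate
11 | tert-butyl{[(4R)-7-{[(4-methoxybenzyl)oxy]methyl}-2,6,6-trimethylocta-1,7-dien-4-yl]oxy}dimethylsilane (metathesis precursor) | C=C(C)C[C@@H](O[Si](C)(C)C(C)(C)C)CC(C)(C)C(=C)COCc1ccc(OC)cc1 | intermediate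
12 | tert-butyl{[(1R)-4-{[(4-methoxybenzyl)oxy]methyl}-3,5,5-trimethylcyclohex-3-en-1-yl]oxy}dimethylsilane (ring A, carotenoid C3 = R) | CC(C)(C)[Si](C)(C)O[C@@H]1CC(C)=C(COCc2ccc(OC)cc2)C(C)(C)C1 | intermediate
13 | [(4R)-4-{[tert-butyl(dimethyl)silyl]oxy}-2,6,6-trimethylcyclohex-1-en-1-yl]methanol | CC(C)(C)[Si](C)(C)O[C@@H]1CC(C)=C(CO)C(C)(C)C1 | intermediate
14 | {[(4R)-4-hydroxy-2,6,6-trimethylcyclohex-1-en-1-yl]methyl}triphenylphosphonium bromide | O[C@@H]1CC(C)=C(C[P+](c2ccccc2)(c2ccccc2)c2ccccc2)C(C)(C)C1.[Br-] | intermediate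
15 | β-apo-8′-carotenal (all-E) | O=C/C(C)=C/C=C/C(C)=C/C=C/C=C(C)/C=C/C=C(C)/C=C/C1=C(C)CCCC1(C)C | starting material
16 | phosphorus ylide of 14, formed in the flask | O[C@@H]1CC(C)=C(C=P(c2ccccc2)(c2ccccc2)c2ccccc2)C(C)(C)C1 | intermediate
17 | (3R)-β-cryptoxanthin, (3R)-β,β-caroten-3-ol (all-E) | O[C@@H]1CC(C)=C(/C=C/C(C)=C/C=C/C(C)=C/C=C/C=C(C)/C=C/C=C(C)/C=C/C2=C(C)CCCC2(C)C)C(C)(C)C1 | intermediate
18 | palmitoleic acid, (9Z)-hexadec-9-enoic acid | CCCCCC/C=C\CCCCCCCC(=O)O | starting material
19 | (3R)-β,β-caroten-3-yl (9Z)-hexadec-9-enoate (CNP0382087.1) | CCCCCC/C=C\CCCCCCCC(=O)O[C@@H]1CC(C)=C(/C=C/C(C)=C/C=C/C(C)=C/C=C/C=C(C)/C=C/C=C(C)/C=C/C2=C(C)CCCC2(C)C)C(C)(C)C1 | target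

**Step count and risks**
Total step count: 11. Longest linear sequence: 11 steps (1 to 19); compounds 7, 15 and 18 enter as purchased materials.

Steps most likely to fail:

1. Step 7 (ring-closing metathesis). The cyclisation may stall because the ruthenacyclobutane that joins C5 to C6 is crowded by quaternary C1 and the C7 ether. The catalyst may decompose before turnover, and ruthenium hydrides may move the methallyl alkene along the chain. Switching to Mo(=CHCMe2Ph)(N-2,6-i-Pr2C6H3)[OCMe(CF3)2]2 would only be a change of conditions. The fallback gives up the metathesis and makes ring A from a preformed cyclohexanone by enol triflate carbonylation. It uses none of compounds 1–12, sets out instead from commercial (4R,6R)-4-hydroxy-2,2,6-trimethylcyclohexanone F1, and comes back to the route at compound 13. F1 would be silylated (t-BuMe2SiCl, imidazole, DMF) to the silyl ether F2. LiN(i-Pr)2 in THF at −78 °C followed by PhNTf2 should give the enol triflate F3: only the methine carbon next to the carbonyl (the later C5) bears an α-hydrogen, so the alkene can form only at C5=C6, and that methine stereocentre is removed by design while the carbinol centre is untouched. Carbonylation with Pd(OAc)2/PPh3, CO (1 atm), MeOH and Et3N in DMF at 60 °C should give the methyl ester F4, and i-Bu2AlH in CH2Cl2 at −78 °C would reduce F4 to 13.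

2. Step 5 (methallylboration). Facial selectivity may be incomplete, since the aldehyde is unbranched at the α-carbon and magnesium salts can erode the selectivity of the allyl transfer; this would leave the antipode in all later material. The fallback sets C3 by kinetic resolution of a terminal epoxide; it sets out from compound 6 and comes back at compound 10. Corey–Chaykovsky methylenation of 6 (Me3S+ I−, n-BuLi, THF, −10 °C) should give the racemic epoxide 2-(3-{[(4-methoxybenzyl)oxy]methyl}-2,2-dimethylbut-3-en-1-yl)oxirane F5. Hydrolytic kinetic resolution with (salen)Co(OAc) (trivalent cobalt; the ligand antipode chosen so that the (R)-epoxide is hydrolysed) and H2O (0.55 equiv) should leave the (S)-epoxide F6. Isopropenylmagnesium bromide with CuI (10 mol%) in THF at −30 °C should open F6 at its CH2 terminus and give 10 without touching the carbinol carbon.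

3. Step 10 (Wittig reaction). Addition of the hindered ylide to the polyene aldehyde may be sluggish, with competing degradation of the light- and oxygen-sensitive polyene and formation of Z isomers that resist equilibration. The fallback is a Julia–Kocienski olefination; it sets out from compound 13 and comes back at compound 17. Mitsunobu reaction of 13 with 2-mercaptobenzothiazole (PPh3, DIAD, THF) should give the benzothiazolyl sulfide F7. Oxidation with (NH4)6Mo7O24/H2O2 in EtOH at 0 °C should give the sulfone F8. Deprotonation with NaN(SiMe3)2 in THF at −78 °C and addition of aldehyde 15, followed by thermal equilibration, should give the tert-butyldimethylsilyl ether of (3R)-β-cryptoxanthin F9, and Bu4NF in THF would release 17.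

**Further compounds**
F1 | step 7 | (4R,6R)-4-hydroxy-2,2,6-trimethylcyclohexanone | O[C@@H]1C[C@@H](C)C(=O)C(C)(C)C1
F2 | step 7 | (4R,6R)-4-{[tert-butyl(dimethyl)silyl]oxy}-2,2,6-trimethylcyclohexanone | CC(C)(C)[Si](C)(C)O[C@@H]1C[C@@H](C)C(=O)C(C)(C)C1
F3 | step 7 | (4R)-4-{[tert-butyl(dimethyl)silyl]oxy}-2,6,6-trimethylcyclohex-1-en-1-yl trifluoromethanesulfonate | CC(C)(C)[Si](C)(C)O[C@@H]1CC(C)=C(OS(=O)(=O)C(F)(F)F)C(C)(C)C1
F4 | step 7 | methyl (4R)-4-{[tert-butyl(dimethyl)silyl]oxy}-2,6,6-trimethylcyclohex-1-ene-1-carboxylate | CC(C)(C)[Si](C)(C)O[C@@H]1CC(C)=C(C(=O)OC)C(C)(C)C1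
F5 | step 5 | racemic 2-(3-{[(4-methoxybenzyl)oxy]methyl}-2,2-dimethylbut-3-en-1-yl)oxirane | C1OC1CC(C)(C)C(=C)COCc1ccc(OC)cc1
F6 | step 5 | (2S)-2-(3-{[(4-methoxybenzyl)oxy]methyl}-2,2-dimethylbut-3-en-1-yl)oxirane | C1O[C@H]1CC(C)(C)C(=C)COCc1ccc(OC)cc1
F7 | step 10 | 2-({[(4R)-4-{[tert-butyl(dimethyl)silyl]oxy}-2,6,6-trimethylcyclohex-1-en-1-yl]methyl}sulfanyl)-1,3-benzothiazole | CC(C)(C)[Si](C)(C)O[C@@H]1CC(C)=C(CSc2nc3ccccc3s2)C(C)(C)C1
F8 | step 10 | 2-({[(4R)-4-{[tert-butyl(dimethyl)silyl]oxy}-2,6,6-trimethylcyclohex-1-en-1-yl]methyl}sulfonyl)-1,3-benzothiazole | CC(C)(C)[Si](C)(C)O[C@@H]1CC(C)=C(CS(=O)(=O)c2nc3ccccc3s2)C(C)(C)C1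
F9 | step 10 | (3R)-β-cryptoxanthin tert-butyldimethylsilyl ether | CC(C)(C)[Si](C)(C)O[C@@H]1CC(C)=C(/C=C/C(C)=C/C=C/C(C)=C/C=C/C=C(C)/C=C/C=C(C)/C=C/C2=C(C)CCCC2(C)C)C(C)(C)C1
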